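**Plan**
Retrosynthetic cuts, in order: the five O–CH3 bonds; O1–C2 together with the C2=C3 unsaturation of ring C; C8a–O1 and C4–C4a as a pair; the Cα=Cβ bond of the cinnamic acid (later C3=C2); the bond from C3 to the 3-methylbutyl chain.
Enabling feature: in ring A, O1 on C8a and the C4 carbonyl on C4a sit on neighbouring carbons, and C4a is flanked by the oxygenated C5. This is the pattern left when a 3-alkoxyaryne accepts an oxygen and an acyl group across its triple bond.
Forward order: rings A and B are bought. The chain is placed on a phosphonoacetate and olefination adds ring B. The aryne step then joins this acid to ring A without closing a ring, and ring C closes afterwards at O1–C2.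
Stereochemistry: the target has no stereocentre. The only defined element on the way is the E alkene from the olefination. It disappears, with the two transient flavanone centres, when ring C is dehydrogenated.

Key step: step 7

Remark: atom labels O1, C2 to C8a and rings A, B, C follow flavone numbering. In the aryne, C1≡C2 is the triple bond, and C3 and C5 carry the methoxyls.

Step 1
Reactants: 1 3,5-dimethoxyphenol
Product: 2 2-bromo-3,5-dimethoxyphenol
Conditions: NBS (1.0 equiv), CH2Cl2, −78 °C → rt
Reagents that add atoms: N-bromosuccinimide, O=C1CCC(=O)N1Br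
Why: Electrophilic aromatic bromination with one equivalent of NBS at low temperature should go mainly to C2, which is ortho to the free hydroxyl, para to a methoxyl, statistically doubled and less crowded than C4 between the two methoxyls, and the positional isomer can be removed by chromatography.

Step 2
Reactants: 2 2-bromo-3,5-dimethoxyphenol
Product: 3 (2-bromo-3,5-dimethoxyphenoxy)trimethylsilane
Conditions: HMDS, THF, reflux; concentrate under vacuum
Reagents that add atoms: hexamethyldisilazane, C[Si](C)(C)N[Si](C)(C)C
Why: O-Silylation of the phenol with HMDS is driven by loss of ammonia, needs neither base nor aqueous work-up, and touches neither the aryl bromide nor the methyl ethers.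

Step 3
Reactants: 3 (2-bromo-3,5-dimethoxyphenoxy)trimethylsilane
Product: 6 3,5-dimethoxy-2-(trimethylsilyl)phenyl trifluoromethanesulfonate, via [2,4-dimethoxy-6-(trimethylsilyloxy)phenyl]lithium 4 (not isolated), via lithium 3,5-dimethoxy-2-(trimethylsilyl)phenoxide 5 (not isolated)
Conditions: n-BuLi, THF, −100 → −78 °C; then Tf2O, −100 → −78 °C; cold aq. NaHCO3
Reagents that add atoms: trifluoromethanesulfonic anhydride, O=S(=O)(C(F)(F)F)OS(=O)(=O)C(F)(F)F
Why: Bromine–lithium exchange gives aryllithium 4, whose carbanion takes the silyl group from the neighbouring oxygen (retro-Brook 1,3 O-to-C shift, driven by formation of the phenoxide), and 5 is O-sulfonylated in the same flask by Tf2O, the standard entry to ortho-silylaryl triflates.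

Step 4
Reactants: 7 triethyl phosphonoacetate; 8 1-bromo-3-methylbutane
Product: 9 ethyl 2-(diethoxyphosphoryl)-5-methylhexanoate (racemic)
Conditions: NaH, THF, 0 °C; then 8, NaI (cat.), reflux
Reagents that add atoms: none
Why: SN2 alkylation of the stabilised phosphonoacetate carbanion with a primary bromide (iodide catalysis) is routine, a small excess of 7 holds back double alkylation, and the new stereocentre is formed as a racemate and vanishes in step 5.

Step 5
Reactants: 9 ethyl 2-(diethoxyphosphoryl)-5-methylhexanoate; 10 3,4,5-trimethoxybenzaldehyde
Product: 11 ethyl (E)-2-(3-methylbutyl)-3-(3,4,5-trimethoxyphenyl)prop-2-enoate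
Conditions: NaH, THF, 0 °C; then 10, 0 °C → reflux
Reagents that add atoms: none
Why: Horner–Wadsworth–Emmons olefination of an aromatic aldehyde with an α-alkyl phosphonoacetate proceeds under equilibrating addition, so the aryl group ends up trans to the ester and the E alkene should dominate.

Step 6
Reactants: 11 ethyl (E)-2-(3-methylbutyl)-3-(3,4,5-trimethoxyphenyl)prop-2-enoate
Product: 12 (E)-2-(3-methylbutyl)-3-(3,4,5-trimethoxyphenyl)prop-2-enoic acid
Conditions: NaOH, EtOH/H2O, reflux; then aq. HCl
Reagents that add atoms: sodium hydroxide NaOH (its oxygen becomes the acid OH), [Na+].[OH-]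
Why: Saponification by acyl–oxygen cleavage needs heat for this hindered conjugated ester, but the aryl methyl ethers and the trisubstituted alkene are inert to aqueous base and the E geometry is kept.

Step 7
Reactants: 6 3,5-dimethoxy-2-(trimethylsilyl)phenyl trifluoromethanesulfonate; 12 (E)-2-(3-methylbutyl)-3-(3,4,5-trimethoxyphenyl)prop-2-enoic acid
Product: 14 (E)-1-(2-hydroxy-4,6-dimethoxyphenyl)-2-(3-methylbutyl)-3-(3,4,5-trimethoxyphenyl)prop-2-en-1-one, via 3,5-dimethoxybenzyne 13 (not isolated)
Conditions: flame-dried CsF (4 equiv), 6 (1.5 equiv), THF (0.02 M), 125 °C, sealed tube; cold aq. NH4Cl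
Reagents that add atoms: none
Why: Fluoride attacks silicon in 6, triflate departs and aryne 13 is released slowly, while surplus CsF turns 12 into its carboxylate. The carboxylate oxygen adds to aryne carbon C1, the aryl anion thus formed at C2 attacks the carbonyl of its own new ester through a strained four-membered alkoxide, and cleavage of the old acyl C–O bond gives the phenoxide ketone, so that C8a–O1 and C4–C4a arise in one operation. The closest known reaction type is the CsF-induced insertion of arynes into the C–O bond of carboxylic acids, which gives ortho-hydroxyaryl ketones and has been run with unsaturated acids and with 3-methoxybenzyne. No ring is closed and no stereocentre is made; the E alkene is a spectator, and the product should stay open because it rests as the conjugated cesium phenoxide until the cold, mildly acidic quench, while any material that does close is simply 15 and enters step 8 unchanged. The regioselectivity that is needed comes from the C3 methoxyl, whose inductive pull and distortion of the triple bond send the nucleophile to C1 and place the charge at C2, the C5 methoxyl being too remote to interfere. Acyl transfer must also outrun protonation of the aryl anion, which the dry, dilute, aprotic medium at 125 °C and the binding of HF by surplus CsF should ensure.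

Step 8
Reactants: 14 (E)-1-(2-hydroxy-4,6-dimethoxyphenyl)-2-(3-methylbutyl)-3-(3,4,5-trimethoxyphenyl)prop-2-en-1-one
Product: 16 5,7-dimethoxy-3-(3-methylbutyl)-2-(3,4,5-trimethoxyphenyl)-4H-chromen-4-one, via trans-3-(3-methylbutyl)flavanone pentamethyl ether 15 (not isolated)
Conditions: I2 (10 mol %), DMSO, 130 °C; aq. Na2S2O3
Reagents that add atoms: none
Why: Iodine/DMSO oxidative cyclisation of a 2'-hydroxychalcone: the phenol closes O1–C2 by 6-endo-trig oxa-Michael addition to give 15, its only enolisable position C3 is iodinated, loss of HI towards C2–H forms the pyranone, and DMSO reoxidises HI to I2, so both transient stereocentres are erased and the geometry of 14 is irrelevant.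

Step 9
Reactants: 16 5,7-dimethoxy-3-(3-methylbutyl)-2-(3,4,5-trimethoxyphenyl)-4H-chromen-4-one
Product: 17 asplenetin, 5,7-dihydroxy-3-(3-methylbutyl)-2-(3,4,5-trihydroxyphenyl)-4H-chromen-4-one
Conditions: BBr3 (10 equiv), CH2Cl2, −78 °C → rt, argon; then ice-water
Reagents that add atoms: none
Why: Lewis-acid cleavage of aryl methyl ethers with excess BBr3 (bromide attacks the methyl group of each boron-complexed ether) is standard for polymethoxyflavones, the saturated side chain and the pyranone are inert, and exclusion of air during the acidic aqueous work-up protects the pyrogallol ring B.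

**Compound list**
1 | 3,5-dimethoxyphenol | COc1cc(O)cc(OC)c1 | starting material
2 | 2-bromo-3,5-dimethoxyphenol | COc1cc(O)c(Br)c(OC)c1 | intermediate
3 | (2-bromo-3,5-dimethoxyphenoxy)trimethylsilane | COc1cc(O[Si](C)(C)C)c(Br)c(OC)c1 | intermediate
4 | [2,4-dimethoxy-6-(trimethylsilyloxy)phenyl]lithium | COc1cc(O[Si](C)(C)C)c([Li])c(OC)c1 | intermediate (not isolated)
5 | lithium 3,5-dimethoxy-2-(trimethylsilyl)phenoxide | [Li+].[O-]c1cc(OC)cc(OC)c1[Si](C)(C)C | intermediate (not isolated)
6 | 3,5-dimethoxy-2-(trimethylsilyl)phenyl trifluoromethanesulfonate | COc1cc(OC)c([Si](C)(C)C)c(OS(=O)(=O)C(F)(F)F)c1 | intermediate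
7 | triethyl phosphonoacetate | CCOC(=O)CP(=O)(OCC)OCC | starting material
8 | 1-bromo-3-methylbutane | CC(C)CCBr | starting material
9 | ethyl 2-(diethoxyphosphoryl)-5-methylhexanoate (racemic at C2) | CCOC(=O)C(CCC(C)C)P(=O)(OCC)OCC | intermediate
10 | 3,4,5-trimethoxybenzaldehyde | COc1cc(C=O)cc(OC)c1OC | starting material
11 | ethyl (E)-2-(3-methylbutyl)-3-(3,4,5-trimethoxyphenyl)prop-2-enoate | CCOC(=O)/C(CCC(C)C)=C/c1cc(OC)c(OC)c(OC)c1 | intermediate
12 | (E)-2-(3-methylbutyl)-3-(3,4,5-trimethoxyphenyl)prop-2-enoic acid | OC(=O)/C(CCC(C)C)=C/c1cc(OC)c(OC)c(OC)c1 | intermediate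
13 | 3,5-dimethoxybenzyne (1,2-didehydro-3,5-dimethoxybenzene) | COC1=CC(OC)=CC#C1 | intermediate (not isolated)
14 | (E)-1-(2-hydroxy-4,6-dimethoxyphenyl)-2-(3-methylbutyl)-3-(3,4,5-trimethoxyphenyl)prop-2-en-1-one | COc1cc(O)c(C(=O)/C(CCC(C)C)=C/c2cc(OC)c(OC)c(OC)c2)c(OC)c1 | intermediate
15 | trans-5,7-dimethoxy-3-(3-methylbutyl)-2-(3,4,5-trimethoxyphenyl)chroman-4-one (racemic, the 2S,3R enantiomer drawn; the cis isomer may accompany it) | O=C1c2c(OC)cc(OC)cc2O[C@H](c2cc(OC)c(OC)c(OC)c2)[C@H]1CCC(C)C | intermediate (not isolated)
16 | 5,7-dimethoxy-3-(3-methylbutyl)-2-(3,4,5-trimethoxyphenyl)-4H-chromen-4-one | CC(C)CCc1c(-c2cc(OC)c(OC)c(OC)c2)oc2cc(OC)cc(OC)c2c1=O | intermediate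
17 | asplenetin | CC(C)CCc1c(-c2cc(O)c(O)c(O)c2)oc2cc(O)cc(O)c2c1=O | target

**Totals**
Total step count: 9.
Longest linear sequence: 6 (steps 1–3 or steps 4–6, followed by steps 7–9).

**Steps most likely to fail**

Step 7.
- Risks: the aryl anion may be protonated before the acyl group migrates, which amounts to plain O-arylation. The hindered, conjugated carbonyl slows the shift. The product phenoxide may also be arylated by a second aryne.
- Fallback: it sets out from 2 and 12 and makes the same ortho-acyloxy aryl anion without an aryne and without any proton source. Steglich esterification (EDC·HCl, DMAP, CH2Cl2) should give 2-bromo-3,5-dimethoxyphenyl (E)-2-(3-methylbutyl)-3-(3,4,5-trimethoxyphenyl)prop-2-enoate F1.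
- Bromine–lithium exchange with n-BuLi in THF at −100 °C then triggers an anionic Fries O-to-C acyl shift. The position of the bromine fixes the regiochemistry. Aqueous work-up returns the route at 14.

Step 8.
- Risks: closure onto a trisubstituted enone that carries a donor aryl group may be slow. Iodination at the tertiary C3 may lag, and nuclear iodination of the electron-rich ring A may compete.
- Fallback: it sets out from 14 and separates ring closure from oxidation. NaOAc in refluxing EtOH should close the ring, and 15 is isolated.
- DDQ in refluxing dioxane then abstracts hydride from C2, which is benzylic to the trimethoxyphenyl ring and α to O1. Loss of the C3 proton follows, and the route is rejoined at 16. No compound outside the list arises (F0).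

Step 1.
- Risks: positional selectivity between C2 and C4 may be poor, and this very activated phenol may over-brominate.
- Fallback: it sets out from 1 and installs silicon by directed ortho-metalation instead of through a bromide. Et2NCOCl with K2CO3 in refluxing MeCN should give 3,5-dimethoxyphenyl diethylcarbamate F2.
- s-BuLi/TMEDA in THF at −78 °C lithiates between the carbamate and a methoxyl, because the carbamate is the stronger director. A TMSCl quench gives 3,5-dimethoxy-2-(trimethylsilyl)phenyl diethylcarbamate F3.
- LiAlH4 in THF, with a neutral work-up, frees 3,5-dimethoxy-2-(trimethylsilyl)phenol F4. n-BuLi at −78 °C converts F4 into 5, where the route is rejoined and the triflation of step 3 follows.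

**Further compounds**
F1 | step 7 | 2-bromo-3,5-dimethoxyphenyl (E)-2-(3-methylbutyl)-3-(3,4,5-trimethoxyphenyl)prop-2-enoate | COc1cc(OC)c(Br)c(OC(=O)/C(CCC(C)C)=C/c2cc(OC)c(OC)c(OC)c2)c1
F0 | step 8 | none | none
F2 | step 1 | 3,5-dimethoxyphenyl diethylcarbamate | CCN(CC)C(=O)Oc1cc(OC)cc(OC)c1
F3 | step 1 | 3,5-dimethoxy-2-(trimethylsilyl)phenyl diethylcarbamate | CCN(CC)C(=O)Oc1cc(OC)cc(OC)c1[Si](C)(C)C
F4 | step 1 | 3,5-dimethoxy-2-(trimethylsilyl)phenol | COc1cc(O)c([Si](C)(C)C)c(OC)c1
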